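**Plan**

- The retrosynthesis opens ring B of the quinolone at three bonds, N-1–C-2, C-4–C-3 and C-4a–C-4. This gives an ortho-iodo-N-methylaniline (ring A with N-1 and its methyl), carbon monoxide (C-4) and 1-hexadecyne (C-3, C-2 and the chain). One more cut, between the chain and the alkyne carbons, leads to 1-bromotetradecane and an acetylide.
- This works because ring B is a vinylogous amide, N-1–C-2=C-3–C-4(=O), fused to ring A at C-4a/C-8a. C-4 is an isolated carbonyl carbon between the aryl carbon C-4a and the C-3=C-2 pair, and N-1 sits ortho to C-4a, within reach of C-2.
- Forward: the C14 chain is joined to the two-carbon acetylide first, and 2-iodoaniline is monomethylated on nitrogen. Ring B, the only ring made, is closed last in one vessel, with the tetradecyl chain placed at C-2 in the same operation.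
- Stereochemistry: the target has no stereocentre and no stereogenic double bond, so nothing has to be controlled. The alkene geometry of the transient enaminone is lost on ring closure.

Key step: step 4

Remark: carbon monoxide is taken from a cylinder and used under a few bar of pressure, lithium acetylide is used as its commercial ethylenediamine complex, and the NHMe group is carried unprotected through the carbonylation.

**Route**

Step 1
Reactants: 1 1-bromotetradecane; 2 lithium acetylide ethylenediamine complex (LiC≡CH·H2NCH2CH2NH2)
Product: 3 1-hexadecyne
Conditions: DMSO, 10 °C to rt; then H2O, pentane extraction, distillation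
Reagents that add atoms: none
Why: SN2 displacement of an unhindered primary bromide by a monolithium acetylide in a dipolar aprotic solvent is the standard acetylide alkylation for terminal alkynes, and an excess of the diamine-stabilised acetylide at or below room temperature should hold back E2 elimination, double alkylation and migration of the triple bond.

Step 2
Reactants: 4 2-iodoaniline
Product: 5 N-(2-iodophenyl)formamide
Conditions: HCO2H (excess), toluene, reflux, Dean–Stark
Reagents that add atoms: formic acid, O=CO
Why: Azeotropic N-formylation of an aniline with formic acid is a simple condensation that puts exactly one carbon on nitrogen, so the following reduction can give only the monomethyl amine, while the aryl iodide is untouched.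

Step 3
Reactants: 5 N-(2-iodophenyl)formamide
Product: 6 2-iodo-N-methylaniline
Conditions: BH3·SMe2, THF, 0 °C to reflux; then MeOH, aq. HCl; then aq. NaOH
Reagents that add atoms: none
Why: Borane reduction of an amide: the electrophilic hydride reduces the formyl C=O to CH2 but does not attack the aryl C–I bond, which LiAlH4 or hydrogenation would put at risk, and acidic methanolysis should free the amine from boron.

Step 4
Reactants: 3 1-hexadecyne; 6 2-iodo-N-methylaniline; 7 carbon monoxide
Product: 10 1-methyl-2-tetradecylquinolin-4(1H)-one, via ynone 8 (not isolated), via enaminone 9 (not isolated)
Conditions: 7 (5 bar), PdCl2(dppf) (cat., dppf = 1,1'-bis(diphenylphosphino)ferrocene), Et3N, THF, 60 °C; then vent, Et2NH, 70 °C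
Reagents that add atoms: diethylamine, CCNCC (its atoms are carried only by intermediate 9 and leave again on ring closure)
Why: Zerovalent palladium, Pd(dppf) formed in situ from PdCl2(dppf), inserts into the C–I bond of 6, carbon monoxide inserts to give the aroyl complex ArC(O)Pd(dppf)I of divalent palladium, and triethylamine-assisted alkynyl transfer from 3 followed by reductive elimination releases ynone 8, which forms C-4a–C-4 and C-4–C-3 around the carbon of 7. Diethylamine, added only after 6 is consumed, adds to the electron-poor C-2 to give the push-pull enaminone 9, whose ortho NHMe group then attacks C-2 and expels diethylamine, which forms N-1–C-2 and is driven by the aromatic 4-quinolone. The closest known reaction type is the palladium-catalysed carbonylative Sonogashira coupling of 2-iodoanilines with terminal alkynes followed by secondary-amine-mediated cyclisation of the 2-aminophenyl ynone to the 4-quinolone. Ring B, the only ring formed, closes by a 6-endo-trig addition–elimination at the enaminone (6-endo-dig if the ynone is attacked directly). No stereocentre arises, and the E geometry of 9 is of no consequence because C-2 becomes tetrahedral during the amine exchange and ends as a ring sp2 carbon. The step needs CO insertion ahead of alkynyl transfer (CO pressure, no CuI cocatalyst), no capture of the aroyl complex by an amine (only the tertiary amine is present at that stage, and the hindered ortho NHMe could only close a four-membered ring), and 6-endo instead of 5-exo closure, which the conjugation of the ynone secures by making only the chain-bearing C-2 electrophilic while the terminal alkyne guarantees hydrogen at C-3.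

**Compound list**

1 | 1-bromotetradecane | CCCCCCCCCCCCCCBr | starting material
2 | lithium acetylide ethylenediamine complex, LiC≡CH·H2NCH2CH2NH2 | [Li]C#C.NCCN | starting material
3 | 1-hexadecyne (hexadec-1-yne) | CCCCCCCCCCCCCCC#C | intermediate
4 | 2-iodoaniline | Nc1ccccc1I | starting material
5 | N-(2-iodophenyl)formamide | O=CNc1ccccc1I | intermediate
6 | 2-iodo-N-methylaniline | CNc1ccccc1I | intermediate
7 | carbon monoxide | [C-]#[O+] | starting material
8 | 1-[2-(methylamino)phenyl]heptadec-2-yn-1-one | CCCCCCCCCCCCCCC#CC(=O)c1ccccc1NC | intermediate
9 | (E)-3-(diethylamino)-1-[2-(methylamino)phenyl]heptadec-2-en-1-one | CCCCCCCCCCCCCC/C(N(CC)CC)=C\C(=O)c1ccccc1NC | intermediate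
10 | 1-methyl-2-tetradecylquinolin-4(1H)-one | CCCCCCCCCCCCCCc1cc(=O)c2ccccc2n1C | target

**Count**

Total step count: 4. Longest linear sequence: 3 steps (4 to 5 to 6 to 10, steps 2, 3 and 4); the alkyne branch (1 + 2 to 3, step 1) joins at step 4.

**Steps most likely to fail**

Step 4. The coupling may proceed without CO insertion, the aroyl complex ArC(O)Pd(dppf)I may be captured by an N–H group, or the ring closure may stall at the enaminone or turn 5-exo. The fallback builds ring B from the other side, by acylating a methyl ketone enolate with a preformed anthranilic unit. It sets out from 3: Markovnikov hydration (HgSO4 cat., aq. H2SO4, MeOH, 60 °C) should give hexadecan-2-one F1. Its kinetic enolate, lithium hexadec-1-en-2-olate F2 (LiN(iPr)2, THF, −78 °C), is acylated at the ester-type carbonyl of purchased N-methylisatoic anhydride (O=C1OC(=O)N(C)c2ccccc12). The ring-opened carbamate loses CO2, and the resulting 1-[2-(methylamino)phenyl]heptadecane-1,3-dione F3 should cyclodehydrate, N-1 onto the chain-bearing ketone, on warming or on aqueous HCl work-up. This comes back to the route at 10.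

Step 1. E2 loss of HBr from the bromide, base-induced migration of the triple bond or a second alkylation of the product acetylide may erode the terminal alkyne. The fallback brings in the two alkyne carbons one at a time and avoids any SN2 step. It sets out from 1: Mg turnings in THF give tetradecylmagnesium bromide F4, which is formylated with N,N-dimethylformamide (0 °C, then aq. HCl) to pentadecanal F5. Ohira–Bestmann homologation (dimethyl (1-diazo-2-oxopropyl)phosphonate, CC(=O)C(=[N+]=[N-])P(=O)(OC)OC, K2CO3, MeOH, rt) then turns the aldehyde into the terminal alkyne and comes back to the route at 3.

Step 3. Borane may cleave the formyl C–N bond instead of reducing the carbonyl, or the reduction may stop at a persistent boron–nitrogen adduct. The fallback uses the formyl group only as a protecting group that enforces monoalkylation and takes the methyl carbon from an electrophile. It sets out from 5: deprotonation and methylation (NaH, MeI, THF, 0 °C) should give N-(2-iodophenyl)-N-methylformamide F6, and hydrolysis of the formamide (KOH, aq. EtOH, reflux) comes back to the route at 6.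

**Further compounds**

F1 | step 4 | hexadecan-2-one | CCCCCCCCCCCCCCC(C)=O
F2 | step 4 | lithium hexadec-1-en-2-olate | [Li]OC(=C)CCCCCCCCCCCCCC
F3 | step 4 | 1-[2-(methylamino)phenyl]heptadecane-1,3-dione | CCCCCCCCCCCCCCC(=O)CC(=O)c1ccccc1NC
F4 | step 1 | tetradecylmagnesium bromide | CCCCCCCCCCCCCC[Mg]Br
F5 | step 1 | pentadecanal | CCCCCCCCCCCCCCC=O
F6 | step 3 | N-(2-iodophenyl)-N-methylformamide | CN(C=O)c1ccccc1I
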